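**Plan**

1. Numbering used throughout: cyclobutane C1–C5–C6–C10; ring C = C1–C2–C3–C4–C5 (2-OAc, 4-OH, CH3-15); ring A = C6–C7–C8–C9–C10 (8-OTig, CH3-14 on C10); butenolide C6–O–C12(=O)–C11(C13H2OAc)=C7. "Exo" is the outer face of the cis-syn-cis 5-4-5 bowl (H-1, H-5, CH3-14 and every oxygen); "endo" is the cleft between rings A and C (CH3-15).
2. Retrosynthesis: cut the ester C–O bonds at C8 and C2 (each formed with inversion from an endo alcohol), then C7=C11 and O–C12 of the butenolide (aldol condensation of a C6 α-keto ester onto a C8 ketone), then C9–C10 and C6–C7 of ring A together in one tethered (3+2) event, then C1–C10/C5–C6 (enone–ketene acetal [2+2]) and ring C (ring-closing metathesis of linalool).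
3. Enabling feature: the C6–C10 bond carries the lactone oxygen at C6, so it can be held as a strained, nucleophilic cyclobutene silyl enol ether (C10=C6–OSi). The endo position at C2 of ring C lies over this bond, so a C2–O–C(=O)–C9 β-keto-ester tether (later lost as CO2) delivers the C9–C8(O)–C7 unit, an enol diazoacetate with C8 as its oxygenated central carbon, to the concave face.
4. Forward order: ring C → cyclobutane → ring A (with a temporary δ-lactone) → butenolide → esters.
5. Stereochemistry: C4 from (R)-linalool; C1/C5 from photocycloaddition anti to the C4 silyloxy group; C10/C6 from the tether; C2 and C8 from exo hydride delivery followed by Mitsunobu inversion.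

Key step: step 10

**Route**

Step 1
Reactants: 1 (R)-(−)-linalool
Product: 2 (1R)-1-methylcyclopent-2-en-1-ol
Conditions: second-generation Grubbs catalyst (1 mol %), CH2Cl2, 40 °C
Reagents that add atoms: none
Why: Ring-closing olefin metathesis of the 1,6-diene expels isobutene and closes the cyclopentene without touching the tertiary carbinol stereocenter, which becomes C4.

Step 2
Reactants: 2 (1R)-1-methylcyclopent-2-en-1-ol
Product: 3 (1R)-1-methylcyclopent-2-en-1-yl tert-butyldimethylsilyl ether
Conditions: TBSOTf, 2,6-lutidine, CH2Cl2, −78 → 0 °C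
Reagents that add atoms: tert-butyldimethylsilyl triflate CC(C)(C)[Si](C)(C)OS(=O)(=O)C(F)(F)F
Why: Silyl triflate silylation of the tertiary alcohol installs a bulky ether that is needed as the facial control element of step 5 and survives to the last step; no stereocenter is affected.

Step 3
Reactants: 3 (1R)-1-methylcyclopent-2-en-1-yl tert-butyldimethylsilyl ether
Product: 4 (4R)-4-(tert-butyldimethylsilyloxy)-4-methylcyclopent-2-en-1-one
Conditions: Rh2(cap)4 (dirhodium tetracaprolactamate, 1 mol %), t-BuOOH, K2CO3, CH2Cl2, 23 °C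
Reagents that add atoms: tert-butyl hydroperoxide CC(C)(C)OO
Why: Dirhodium caprolactamate/hydroperoxide allylic oxidation converts the only allylic CH2 into the enone carbonyl (future C2), trapping of the allyl radical at the terminus remote from the quaternary carbon being favoured sterically.

Step 4
Reactants: 5 3,3-dimethoxyprop-1-ene
Product: 6 1,1-dimethoxyprop-1-ene
Conditions: RuCl2(PPh3)3 (0.5 mol %), neat, 120 °C, then distillation
Reagents that add atoms: none
Why: Ruthenium hydride-mediated allyl-to-propenyl double-bond isomerization of the unsaturated acetal gives the ketene acetal; no stereocenter is involved.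

Step 5
Reactants: 4 (4R)-4-(tert-butyldimethylsilyloxy)-4-methylcyclopent-2-en-1-one; 6 1,1-dimethoxyprop-1-ene
Product: 7 cis-fused 4-exo-(tert-butyldimethylsilyloxy)-6,6-dimethoxy-4-endo-methyl-7-methylbicyclo[3.2.0]heptan-2-one (both C7 epimers; bicyclic C7 is C10)
Conditions: hν (Pyrex, λ > 300 nm), excess 6, CH2Cl2, −40 °C
Reagents that add atoms: none
Why: Triplet enone–alkene [2+2] photocycloaddition in which the head-to-tail preference of electron-rich alkenes places the acetal carbon (C6) on the enone β-carbon (C5), the five-membered enone enforces a cis ring fusion, and approach anti to the silyloxy group, which leans over the enone π-face, sets C1 and C5 relative to C4; the C10 configuration is erased in step 9.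

Step 6
Reactants: 7 photoadduct
Product: 9 4-exo-(tert-butyldimethylsilyloxy)-2-endo-hydroxy-4-endo-methyl-7-methylbicyclo[3.2.0]heptan-6-one, via ketal alcohol 8 (not isolated)
Conditions: NaBH4, MeOH, −40 °C; then 1 M HCl, THF, 0 → 23 °C
Reagents that add atoms: water O
Why: Borohydride reduction from the convex face, the concave face being screened by the cyclobutane, gives the endo C2 alcohol (new stereocenter), and aqueous acid then hydrolyses the dimethyl ketal to the cyclobutanone while the tertiary silyl ether survives.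

Step 7
Reactants: 9 hydroxy cyclobutanone
Product: 10 2-endo-(3-oxobutanoyloxy) ester of 9
Conditions: 2,2,6-trimethyl-4H-1,3-dioxin-4-one, toluene, 110 °C
Reagents that add atoms: 2,2,6-trimethyl-4H-1,3-dioxin-4-one CC1=CC(=O)OC(C)(C)O1
Why: Thermal retro-[4+2] of the dioxinone releases acetylketene, which acetoacetylates the hindered secondary alcohol under neutral conditions; no stereocenter changes.

Step 8
Reactants: 10 acetoacetate
Product: 11 2-endo-(2-diazo-3-oxobutanoyloxy) ester of 9
Conditions: 4-acetamidobenzenesulfonyl azide, Et3N, MeCN, 0 → 23 °C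
Reagents that add atoms: 4-acetamidobenzenesulfonyl azide CC(=O)Nc1ccc(cc1)S(=O)(=O)N=[N+]=[N-]
Why: Regitz diazo transfer to the active methylene of the β-keto ester (future C9), the far less acidic cyclobutanone α-position being untouched.

Step 9
Reactants: 11 diazo ester
Product: 12 2-endo-[2-diazo-3-(triethylsilyloxy)but-3-enoyloxy]-4-exo-(tert-butyldimethylsilyloxy)-4-endo-methyl-7-methyl-6-(triethylsilyloxy)bicyclo[3.2.0]hept-6-ene
Conditions: TESOTf (2.5 equiv), Et3N, CH2Cl2, −78 → 0 °C
Reagents that add atoms: triethylsilyl triflate CC[Si](CC)(CC)OS(=O)(=O)C(F)(F)F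
Why: Soft enolization–silylation converts the methyl ketone into the enol diazoacetate and the cyclobutanone into the tetrasubstituted C10=C6 silyl enol ether, enolization toward the ring-fusion carbon C5 being excluded by strain; C10 becomes planar.

Step 10
Reactants: 12 bis(silyl enol ether) diazo ester
Product: 13 tetracyclic lactone: cis-syn-cis 5-4-5 tricycle with a δ-lactone C2(endo)–O–C(=O)–C9, a C8=C9 enol ether (8-OSiEt3), 6-exo-OSiEt3, CH3-14 exo, 4-exo-OTBS
Conditions: Rh2(OAc)4 (1 mol %), CH2Cl2 (2 mM, syringe-pump addition), 4 Å MS, 23 °C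
Reagents that add atoms: none
Why: Proposed new method: Rh2(OAc)4 turns the enol diazoacetate into an electrophilic rhodium carbenoid at C9, which is attacked by C10, the nucleophilic β-carbon of the tethered silyl enol ether, to give a zwitterion (C6 silyloxocarbenium ion and rhodium-bound 2-silyloxyallyl unit C9–C8–C7) that collapses by C7–C6 bond formation with loss of the metal; the closest known reactions are the formal (3+2) annulation of rhodium vinylcarbenoids with enol ethers (through donor–acceptor cyclopropanes or zwitterions) and the intramolecular cyclopropanation of homoallylic diazoacetates, but a tethered version on a tetrasubstituted cyclobutene enol ether has not been shown. The temporary six-membered lactone closes in a 6-exo mode (C10 inside the new ring, C6 outside), and ring A closes by 5-exo attack of the allyl terminus C7 on the exocyclic C6 oxocarbenium bond (enol-endo with respect to C7=C8), the closure mode of donor–acceptor vinylcyclopropane-to-cyclopentene ring expansions. C10 is set by the tether, since a lactone fused both to ring C through the endo C2–O bond and to the cyclobutane can place C9 only on the concave face, which pushes CH3-14 to the convex face; C6 follows because a five-membered ring can only be cis-fused to the cyclobutane, so C7 enters on the same face and the silyloxy group ends up exo. The step needs regioselectivity for C9–C10 bonding (secured by the polarity of the enol ether and by the tether, because attack at the vinylogous carbon C7 would require an eight-membered ring), chemoselectivity for C–C over C–O ring closure (secured by the carbon-nucleophilic enol silane terminus) and suppression of intermolecular reactions (slow addition at high dilution). Release of cyclobutene strain on pyramidalization and the intramolecularity are expected to offset the steric cost of forming the C10 quaternary carbon.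

Step 11
Reactants: 13 tetracyclic lactone
Product: 15 2-endo-hydroxy-6-exo-hydroxy-8-ketone of the tricycle (4-exo-OTBS retained), via keto acid 14 (not isolated)
Conditions: LiOH, THF–H2O, 0 → 23 °C; then AcOH–THF–H2O, 45 °C
Reagents that add atoms: none
Why: Saponification of the β-silyloxy enoate lactone, decarboxylation of the β-keto acid on acidification and acidolysis of the tertiary triethylsilyl ether remove the tether without trace (C9 becomes CH2) while the tert-butyldimethylsilyl ether survives and no stereocenter is touched; elimination of the C6 oxygen is disfavoured because it would place a double bond at the cyclobutane ring fusion.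

Step 12
Reactants: 15 diol ketone
Product: 16 2-exo-acetoxy-6-exo-hydroxy-8-ketone
Conditions: PMe3, DIAD, AcOH, THF, 0 → 23 °C
Reagents that add atoms: acetic acid CC(=O)O
Why: Mitsunobu esterification with a small phosphine (the alcohol sits in the cleft) inverts C2 by SN2 attack of acetate from the open exo face, while the tertiary C6 alcohol cannot react; any transannular hemiketal between the C2 hydroxyl and the C8 ketone is in equilibrium with the reacting open form and cannot dehydrate (bridgehead olefin).

Step 13
Reactants: 16 acetoxy hydroxy ketone; 17 3-bromo-2-oxopropanoic acid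
Product: 19 6-O-(3-bromo-2-oxopropanoyl) ester of 16, via 3-bromo-2-oxopropanoyl chloride 18 (not isolated)
Conditions: 17, 1-chloro-N,N,2-trimethylprop-1-en-1-amine, CH2Cl2, 0 °C; then 16, 2,6-lutidine, −40 → 0 °C
Reagents that add atoms: none
Why: Acylation of the tertiary cyclobutanol by a highly electrophilic α-keto acid chloride generated under neutral conditions, with a hindered base that is slow to be alkylated by the bromo ketone; no stereocenter changes.

Step 14
Reactants: 19 bromopyruvate ester
Product: 22 8-oxo butenolide: 2-exo-acetoxy-13-acetoxy-8-oxo-7(11)-en-12,6-olide 4-O-TBS ether, via acetoxypyruvate ester 20 (not isolated), via aldol adduct 21 (not isolated)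
Conditions: KOAc, AcOH, DMF, 23 → 60 °C
Reagents that add atoms: potassium acetate CC(=O)[O-].[K+]
Why: SN2 displacement of the α-bromo ketone by acetate is followed by intramolecular aldol condensation, a 5-(enolexo)-exo-trig attack of C7 on the pyruvate ketone and then E1cB dehydration to the tetrasubstituted butenolide; the competing attack by C9 gives a bridged aldol that cannot dehydrate (Bredt's rule) and reverts.

Step 15
Reactants: 22 8-oxo butenolide
Product: 23 8-endo-alcohol
Conditions: NaBH4, CeCl3·7H2O, MeOH, −78 °C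
Reagents that add atoms: none
Why: Luche 1,2-reduction of the enone carbonyl, hydride adding from the exo face because the endo face of ring A is closed by the cyclobutane and ring C, which gives the endo C8 alcohol.

Step 16
Reactants: 23 8-endo-alcohol; 24 tiglic acid
Product: 25 4-O-(tert-butyldimethylsilyl) ether of the target
Conditions: PMe3, DIAD, toluene, 0 → 23 °C
Reagents that add atoms: none
Why: Mitsunobu esterification with inversion sets the exo C8 tiglate (a small phosphine is chosen because the alcohol points into the cleft); the lactone on C11 destabilizes an allyl cation and C11 is fully substituted, so direct SN2 is expected, and the E acid cannot isomerize to a more stable form.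

Step 17
Reactants: 25 silyl ether
Product: 26 target CNP0210373.1
Conditions: HF·pyridine, THF, 0 → 23 °C
Reagents that add atoms: none
Why: Fluoride-mediated cleavage of the tertiary silyl ether under acidic, non-nucleophilic conditions that spare the three esters and the butenolide; no stereocenter is touched.

**Compound list**

1 | (R)-(−)-linalool, (3R)-3,7-dimethylocta-1,6-dien-3-ol | C=C[C@](C)(O)CCC=C(C)C | starting material
2 | (1R)-1-methylcyclopent-2-en-1-ol | C[C@]1(O)C=CCC1 | intermediate
3 | (1R)-1-methylcyclopent-2-en-1-yl tert-butyldimethylsilyl ether | C[C@]1(O[Si](C)(C)C(C)(C)C)C=CCC1 | intermediate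
4 | (4R)-4-(tert-butyldimethylsilyloxy)-4-methylcyclopent-2-en-1-one | C[C@]1(O[Si](C)(C)C(C)(C)C)C=CC(=O)C1 | intermediate
5 | 3,3-dimethoxyprop-1-ene (acrolein dimethyl acetal) | C=CC(OC)OC | starting material
6 | 1,1-dimethoxyprop-1-ene | CC=C(OC)OC | intermediate
7 | photoadduct: cis-fused 4-exo-(TBSO)-6,6-dimethoxy-4-endo-methyl-7-methylbicyclo[3.2.0]heptan-2-one (C7 epimers) | CC1[C@@H]2C(=O)C[C@@](C)(O[Si](C)(C)C(C)(C)C)[C@@H]2C1(OC)OC | intermediate
8 | ketal alcohol: 2-endo-hydroxy analogue of 7 (not isolated) | CC1[C@@H]2[C@H](O)C[C@@](C)(O[Si](C)(C)C(C)(C)C)[C@@H]2C1(OC)OC | intermediate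
9 | 4-exo-(TBSO)-2-endo-hydroxy-4-endo-methyl-7-methylbicyclo[3.2.0]heptan-6-one | CC1[C@@H]2[C@H](O)C[C@@](C)(O[Si](C)(C)C(C)(C)C)[C@@H]2C1=O | intermediate
10 | 2-endo-(3-oxobutanoyloxy) ester of 9 | CC1[C@@H]2[C@H](OC(=O)CC(C)=O)C[C@@](C)(O[Si](C)(C)C(C)(C)C)[C@@H]2C1=O | intermediate
11 | 2-endo-(2-diazo-3-oxobutanoyloxy) ester of 9 | CC1[C@@H]2[C@H](OC(=O)C(=[N+]=[N-])C(C)=O)C[C@@](C)(O[Si](C)(C)C(C)(C)C)[C@@H]2C1=O | intermediate
12 | enol diazoacetate with C10=C6 silyl enol ether (bis-triethylsilyl) | CC=1[C@@H]2[C@H](OC(=O)C(=[N+]=[N-])C(=C)O[Si](CC)(CC)CC)C[C@@](C)(O[Si](C)(C)C(C)(C)C)[C@@H]2C=1O[Si](CC)(CC)CC | intermediate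
13 | tetracyclic lactone: δ-lactone C2(endo)–O–C(=O)–C9, C8=C9 enol ether (8-OSiEt3), 6-exo-OSiEt3, 4-exo-OTBS | CC[Si](CC)(CC)OC1=C2C(=O)O[C@@H]3C[C@@](C)(O[Si](C)(C)C(C)(C)C)[C@H]4[C@@H]3[C@]2(C)[C@@]4(O[Si](CC)(CC)CC)C1 | intermediate
14 | keto acid: 9-carboxy-8-oxo-2-endo-hydroxy-6-exo-OSiEt3 tricycle (not isolated) | O=C1C(C(=O)O)[C@]2(C)[C@@H]3[C@H](O)C[C@@](C)(O[Si](C)(C)C(C)(C)C)[C@@H]3[C@]2(O[Si](CC)(CC)CC)C1 | intermediate
15 | 2-endo-hydroxy-6-exo-hydroxy-8-ketone (4-exo-OTBS) | O=C1C[C@]2(C)[C@@H]3[C@H](O)C[C@@](C)(O[Si](C)(C)C(C)(C)C)[C@@H]3[C@]2(O)C1 | intermediate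
16 | 2-exo-acetoxy-6-exo-hydroxy-8-ketone (4-exo-OTBS) | O=C1C[C@]2(C)[C@@H]3[C@@H](OC(C)=O)C[C@@](C)(O[Si](C)(C)C(C)(C)C)[C@@H]3[C@]2(O)C1 | intermediate
17 | 3-bromo-2-oxopropanoic acid (bromopyruvic acid) | OC(=O)C(=O)CBr | starting material
18 | 3-bromo-2-oxopropanoyl chloride (not isolated) | ClC(=O)C(=O)CBr | intermediate
19 | 6-O-(3-bromo-2-oxopropanoyl) ester of 16 | O=C1C[C@]2(C)[C@@H]3[C@@H](OC(C)=O)C[C@@](C)(O[Si](C)(C)C(C)(C)C)[C@@H]3[C@]2(OC(=O)C(=O)CBr)C1 | intermediate
20 | 6-O-(3-acetoxy-2-oxopropanoyl) ester of 16 (not isolated) | O=C1C[C@]2(C)[C@@H]3[C@@H](OC(C)=O)C[C@@](C)(O[Si](C)(C)C(C)(C)C)[C@@H]3[C@]2(OC(=O)C(=O)COC(C)=O)C1 | intermediate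
21 | aldol adduct: 11-hydroxy-7,11-dihydro lactone (C7 and C11 epimers, not isolated) | O=C1C[C@]2(C)[C@@H]3[C@@H](OC(C)=O)C[C@@](C)(O[Si](C)(C)C(C)(C)C)[C@@H]3[C@@]23OC(=O)C(O)(COC(C)=O)C13 | intermediate
22 | 8-oxo butenolide: 2-exo,13-diacetoxy-8-oxo-7(11)-en-12,6-olide 4-O-TBS ether | O=C1C[C@]2(C)[C@@H]3[C@@H](OC(C)=O)C[C@@](C)(O[Si](C)(C)C(C)(C)C)[C@@H]3[C@@]23OC(=O)C(COC(C)=O)=C13 | intermediate
23 | 8-endo-alcohol of 22 | O[C@@H]1C[C@]2(C)[C@@H]3[C@@H](OC(C)=O)C[C@@](C)(O[Si](C)(C)C(C)(C)C)[C@@H]3[C@@]23OC(=O)C(COC(C)=O)=C13 | intermediate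
24 | tiglic acid, (E)-2-methylbut-2-enoic acid | C/C=C(\C)C(=O)O | starting material
25 | 4-O-(tert-butyldimethylsilyl) ether of the target (8-exo-tiglate) | C/C=C(\C)C(=O)O[C@H]1C[C@]2(C)[C@@H]3[C@@H](OC(C)=O)C[C@@](C)(O[Si](C)(C)C(C)(C)C)[C@@H]3[C@@]23OC(=O)C(COC(C)=O)=C13 | intermediate
26 | CNP0210373.1: 2-exo,13-diacetoxy-4-exo-hydroxy-8-exo-tigloyloxy-7(11)-en-12,6-olide of the cis-syn-cis 5-4-5 skeleton | C/C=C(\C)C(=O)O[C@H]1C[C@]2(C)[C@@H]3[C@@H](OC(C)=O)C[C@@](C)(O)[C@@H]3[C@@]23OC(=O)C(COC(C)=O)=C13 | target

**Step count**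

Total: 17 steps. Longest linear sequence: 16 steps (steps 1–3 and 5–17).

**Steps most likely to fail**

Step 10 (Proposed new method). The zwitterion may close through oxygen or lose its silyl group from the C6 oxocarbenium ion before the C7–C6 bond forms. Alternatively, the hindered tetrasubstituted enol ether may react too slowly, so that C–H insertion or dimerization of the carbenoid takes over. The fallback uses known chemistry and sets out from 10. Silylation (TESOTf, Et3N) gives the bis(triethylsilyl enol ether) F1. Oxidative coupling of the two enol silanes with (NH4)2Ce(NO3)6 and NaHCO3 in MeCN forms C9–C10 inside the same six-membered lactone, again on the concave face, to give the 1,4-diketone lactone F2. Saponification and decarboxylation (LiOH, then AcOH) give the methyl ketone–cyclobutanone F3. Intramolecular aldol addition of the methyl ketone to the strained cyclobutanone (K2CO3, MeOH), which cannot dehydrate, closes C7–C6 and returns to the route at 15.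

Step 5. The alkene may add to the face that carries the silyloxy group, because the methyl and silyloxy groups compete for facial control. The fallback sets out from 6 and applies when the cycloaddition prefers the silyloxy face. (S)-Linalool F4 is taken through the conditions of steps 1–3, by way of (1S)-1-methylcyclopent-2-en-1-ol F5 and its silyl ether F6, to the enantiomeric enone F7. Its adduct with 6 on the silyloxy face, the syn photoadduct F8, has the required configuration at C1 and C5. C4 is then corrected: E1cB loss of silanol (DBU) gives the bicyclic enone F9; nucleophilic epoxidation from the exo face (H2O2, NaOH) gives the epoxy ketone F10; reductive opening (SmI2, THF–MeOH, −78 °C) gives the β-hydroxy ketone F11 with the 4-exo-hydroxyl; silylation (TBSOTf, 2,6-lutidine) returns to the route at 7.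

Step 13. The bromo keto acid chloride may decompose or alkylate the base before it acylates the hindered tertiary cyclobutanol, and the β-hydroxy ketone may cleave by retro-aldol reaction. The fallback sets out from 16. Acylation with methyl chlorooxoacetate (pyridine, DMAP) gives the methyl oxalate F12. Dieckmann-type Claisen cyclization of the C7 enolate onto the methyl ester (LiN(SiMe3)2, THF, −78 °C) gives the 11-hydroxy butenolide F13, whose regiochemistry is guarded by the same Bredt argument as in step 14. Triflation (Tf2O, 2,6-di-tert-butylpyridine) gives the enol triflate F14. Stille coupling with (acetoxymethyl)tributylstannane (Pd(PPh3)4, LiCl, CuI, DMF) installs C13 and returns to the route at 22.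

**Further compounds**

F1 | step 10 | bis(triethylsilyl enol ether) of 10 | CC=1[C@@H]2[C@H](OC(=O)C=C(C)O[Si](CC)(CC)CC)C[C@@](C)(O[Si](C)(C)C(C)(C)C)[C@@H]2C=1O[Si](CC)(CC)CC
F2 | step 10 | 1,4-diketone lactone (C9–C10 coupled, 9-acetyl δ-lactone on the cyclobutanone) | CC(=O)C1C(=O)O[C@@H]2C[C@@](C)(O[Si](C)(C)C(C)(C)C)[C@H]3[C@@H]2[C@]1(C)C3=O
F3 | step 10 | methyl ketone–cyclobutanone (10-(2-oxopropyl), 2-endo-hydroxy) | CC(=O)C[C@]1(C)[C@@H]2[C@H](O)C[C@@](C)(O[Si](C)(C)C(C)(C)C)[C@@H]2C1=O
F4 | step 5 | (S)-linalool | C=C[C@@](C)(O)CCC=C(C)C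
F5 | step 5 | (1S)-1-methylcyclopent-2-en-1-ol | C[C@@]1(O)C=CCC1
F6 | step 5 | (1S)-1-methylcyclopent-2-en-1-yl tert-butyldimethylsilyl ether | C[C@@]1(O[Si](C)(C)C(C)(C)C)C=CCC1
F7 | step 5 | (4S)-4-(tert-butyldimethylsilyloxy)-4-methylcyclopent-2-en-1-one | C[C@@]1(O[Si](C)(C)C(C)(C)C)C=CC(=O)C1
F8 | step 5 | syn photoadduct (4-endo-OTBS, 4-exo-methyl; C1/C5 as in 7) | CC1[C@@H]2C(=O)C[C@](C)(O[Si](C)(C)C(C)(C)C)[C@@H]2C1(OC)OC
F9 | step 5 | 6,6-dimethoxy-4,7-dimethylbicyclo[3.2.0]hept-3-en-2-one | CC1[C@@H]2C(=O)C=C(C)[C@@H]2C1(OC)OC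
F10 | step 5 | 3,4-exo-epoxy ketone | CC1[C@@H]2C(=O)[C@H]3O[C@@]3(C)[C@@H]2C1(OC)OC
F11 | step 5 | 4-exo-hydroxy-6,6-dimethoxy-4-endo-methyl-7-methylbicyclo[3.2.0]heptan-2-one | CC1[C@@H]2C(=O)C[C@@](C)(O)[C@@H]2C1(OC)OC
F12 | step 13 | 6-O-(methoxyoxalyl) ester of 16 | O=C1C[C@]2(C)[C@@H]3[C@@H](OC(C)=O)C[C@@](C)(O[Si](C)(C)C(C)(C)C)[C@@H]3[C@]2(OC(=O)C(=O)OC)C1
F13 | step 13 | 11-hydroxy-8-oxo butenolide (enol form) | O=C1C[C@]2(C)[C@@H]3[C@@H](OC(C)=O)C[C@@](C)(O[Si](C)(C)C(C)(C)C)[C@@H]3[C@@]23OC(=O)C(O)=C13
F14 | step 13 | 11-(trifluoromethylsulfonyloxy)-8-oxo butenolide | O=C1C[C@]2(C)[C@@H]3[C@@H](OC(C)=O)C[C@@](C)(O[Si](C)(C)C(C)(C)C)[C@@H]3[C@@]23OC(=O)C(OS(=O)(=O)C(F)(F)F)=C13
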